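The decision is which recipe to run for L, south or east, and two of us read the earlier runs differently.

| setting | grey | ochre | violet | amber | south | east |
|---|---|---|---|---|---|---|
| X | 0.029 M | 0.055 M | 0.099 M | 0.10 M | 0.10 M | 0.030 M |
| Q | 0.15 M | 0.15 M | 0.15 M | 0.39 M | 0.150 M | 0.600 M |
| Z | 0.10 M | 0.10 M | 0.10 M | 0.10 M | 0.100 M | 0.100 M |
| temperature | 70 °C | 92 °C | 70 °C | 92 °C |  |  |
| remark | run made earlier | run made earlier | run made earlier | run made earlier | at 60 °C until 4.0 min, from then on at 100 °C | at 60 °C throughout |
| time |  |  |  |  | 8.0 min | 8.0 min |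

grey run (percent of the X charged)

| time / min | L / % | G / % | D / % |
|---|---|---|---|
| 0.200 | 0 | 1 | 0 |
| 0.417 | 0 | 0 | 0 |
| 0.667 | 0 | 4 | 0 |
| 1.33 | 0 | 7 | 0 |
| 2.50 | 3 | 19 | 0 |

ochre run (percent of the X charged)

| time / s | L / % | G / % | D / % |
|---|---|---|---|
| 10.0 | 0 | 1 | 0 |
| 12.0 | 0 | 7 | 1 |
| 25.0 | 4 | 6 | 0 |
| 50.0 | 1 | 22 | 4 |

violet run (percent of the X charged)

| time / min | L / % | G / % | D / % |
|---|---|---|---|
| 0.200 | 0 | 0 | 1 |
| 0.667 | 0 | 0 | 1 |
| 1.33 | 0 | 6 | 0 |
| 2.00 | 2 | 13 | 0 |
| 2.50 | 0 | 14 | 1 |

amber run (percent of the X charged)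

| time / s | L / % | G / % | D / % |
|---|---|---|---|
| 10.0 | 3 | 5 | 0 |
| 20.0 | 4 | 10 | 5 |
| 30.0 | 9 | 15 | 11 |
| 40.0 | 13 | 20 | 15 |
| 50.0 | 19 | 22 | 20 |

(scatter of a reading: 1.5 percentage points)

* which of the two ends with the higher share of L in all that became L or G or D ("neither" if they lie within 2 percentage points) (south / east / neither)
* share of L in all that became L or G or D, south
* share of L in all that became L or G or D, east

- in percentages every species weighs as the X in it: one D counts as two

The first chemist takes L over G as it stands in the flask, about 0.08 at 0.15 M of Q and 0.85 at 0.39 M, so roughly the square of Q. That carries east to about 2, to be trimmed for D and for the lag before L appears.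

I hold that a ratio read during the lag leaves out material still on its way, so I look at what amber adds late, between 30.0 s and 50.0 s. There L gains, with D counted at half its percentage on my assumption that each D is one L joined to one X, 15 percentage points, while G gains 7 points. I assume one pool that Q carries toward L and Z carries off to G, which these runs cannot test, since Z stands at 0.10 M in amber as in the others. Dividing the late gain toward L by the late gain of G and by the charged ratio of Q to Z gives 0.531, a reading that carries the scatter of the L, D and G figures at both times, and this split constant s is what I carry, taking it to be the same at 60 °C as at 92 °C.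

East can be frozen, because even 3 Q on each X, as the tris adduct L requires, costs 15.0% of its Q. Its ratio toward L is therefore 3.19. If the lag is over by 8.0 min and D stays small, the share of L is 76.1%, my own figure and higher than the first chemist's trimmed one. South charges 1.50 Q per X, which cannot be frozen, and it holds more X to eat L into D, so I expect a low share there and choose east.

The forecast, made by the first chemist with the words “Allowing for the lag”, says east, with 9% for south and 55% for east.

The simulation gives east, with 6.23% for south and 74.2% for east.

    X + Q → J (k = 0.0370 M⁻¹ s⁻¹, Ea = 51.0 kJ mol⁻¹)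
    Q + J → E (k = 0.0120 M⁻¹ s⁻¹, Ea = 80.0 kJ mol⁻¹)
    Q + E → L (k = 0.0110 M⁻¹ s⁻¹, Ea = 76.0 kJ mol⁻¹)
    J + Z → G (k = 0.0180 M⁻¹ s⁻¹, Ea = 78.0 kJ mol⁻¹)
    X + L → D (k = 0.240 M⁻¹ s⁻¹, Ea = 69.0 kJ mol⁻¹)
    (constants at 60 °C)

East still held 88.1% of its Q and 94.0% of its Z at 8.00 min, so the freeze held. The main reason the recipes part is the concentration of Q: east given south's Q, with its other settings kept, falls from 74.2% to 14.3%. Reading L as it stands keeps its ground early, for east read at 2.0 min shows 48.0%, with 46.3% still standing as J and 26.6% as E.

For east with 1.0 M of Q, s gives a ratio of 5.31 and so a share of 84.2%; the simulated flask gives 85.3%.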